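The pyranone (ring C) is disconnected at O1–C8a, C4–C4a and O1–C2. Ring A carbons C4a and C8a are neighbours that carry the carbonyl carbon C4 and the ring oxygen O1, and the C5 oxygen flanks C4a. A 3,5-dimethoxybenzyne spanning C4a–C8a is therefore polarised to accept a carboxylate oxygen at C8a and pass the acyl carbon to C4a. In one operation the aryne inserts into the C(=O)–O bond of a β-methoxyacrylate that already holds ring B (β-carbon) and the isopentyl chain (α-carbon), and the liberated phenoxide closes ring C at C2 with loss of methoxide. Five aryl methyl ethers are cleaved last.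

Key step: step 7

Remark: 11 is racemic, and the enol ether double bond of 12–16 and 18–20 is expected as an E/Z mixture and is drawn without geometry because both isomers converge in step 7; flavone numbering is used for the atoms of rings A, B and C.

Step 1
Reactants: 1 3,5-dimethoxyphenol
Product: 2 3,5-dimethoxyphenyl N-isopropylcarbamate
Conditions: i-PrNCO, Et3N (cat.), CH2Cl2, rt
Reagents that add atoms: isopropyl isocyanate, CC(C)N=C=O
Why: Amine-catalysed addition of the phenol O–H to the isocyanate (carbamoylation) installs a strong ortho-directing group that can later be removed under mild basic conditions.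

Step 2
Reactants: 2 3,5-dimethoxyphenyl N-isopropylcarbamate
Product: 6 3,5-dimethoxy-2-(trimethylsilyl)phenyl N-isopropylcarbamate, via N-silyl carbamate 3 (not isolated), via aryllithium 4 (not isolated), via bis-silyl carbamate 5 (not isolated)
Conditions: Me3SiOTf, TMEDA, Et2O, 0 °C → rt; s-BuLi, TMEDA, −78 °C; Me3SiCl, −78 °C → rt; aq. NaHSO4
Reagents that add atoms: chlorotrimethylsilane, C[Si](C)(C)Cl
Why: Directed ortho-metalation: after transient N-silylation of the carbamate N–H, the O-carbamate and the adjacent methoxy group jointly direct s-BuLi to C2 (C6 is equivalent) in preference to C4 between the two methoxy groups, Me3SiCl traps the aryllithium and the N–Si bond is hydrolysed on work-up, the site of silylation being checked by NOE from SiMe3 to a single OMe.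

Step 3
Reactants: 6 3,5-dimethoxy-2-(trimethylsilyl)phenyl N-isopropylcarbamate
Product: 8 3,5-dimethoxy-2-(trimethylsilyl)phenyl trifluoromethanesulfonate, via silylphenol 7 (not isolated)
Conditions: DBU, Et2NH, MeCN, 40 °C; then PhNTf2, rt
Reagents that add atoms: N-phenylbis(trifluoromethanesulfonimide), O=S(=O)(N(c1ccccc1)S(=O)(=O)C(F)(F)F)C(F)(F)F
Why: E1cB cleavage of the N–H carbamate by DBU, with diethylamine capturing the isocyanate as a urea, frees the phenoxide, which is O-sulfonylated in the same flask by PhNTf2 so that the protodesilylation-prone silylphenol is never isolated.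

Step 4
Reactants: 9 ethyl 3-oxo-3-(3,4,5-trimethoxyphenyl)propanoate; 10 1-bromo-3-methylbutane
Product: 11 ethyl 5-methyl-2-(3,4,5-trimethoxybenzoyl)hexanoate
Conditions: K2CO3, KI (cat.), acetone, reflux
Reagents that add atoms: none
Why: SN2 C-alkylation of the doubly stabilised β-keto ester enolate by a primary halide (iodide formed in situ, Finkelstein exchange) should stop at monoalkylation because the product is less acidic and more crowded; the new stereocentre is formed racemic and is erased in step 5.

Step 5
Reactants: 11 ethyl 5-methyl-2-(3,4,5-trimethoxybenzoyl)hexanoate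
Product: 13 ethyl 3-methoxy-2-(3-methylbutyl)-3-(3,4,5-trimethoxyphenyl)prop-2-enoate, via potassium enolate 12 (not isolated)
Conditions: KN(SiMe3)2, THF–DMPU, −78 °C; Me2SO4, −78 → 0 °C
Reagents that add atoms: dimethyl sulfate, COS(=O)(=O)OC
Why: O-alkylation of an ambident enolate: a dissociated potassium enolate in a dipolar aprotic medium reacts with the hard electrophile Me2SO4 at oxygen, and C-methylation is further disfavoured because it would create a quaternary carbon; either double-bond geometry is acceptable.

Step 6
Reactants: 13 ethyl 3-methoxy-2-(3-methylbutyl)-3-(3,4,5-trimethoxyphenyl)prop-2-enoate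
Product: 15 3-methoxy-2-(3-methylbutyl)-3-(3,4,5-trimethoxyphenyl)prop-2-enoic acid, via lithium carboxylate 14 (not isolated)
Conditions: LiOH·H2O, THF/MeOH/H2O, 60 °C; then AcOH to pH ≈ 5, 0 °C, extraction
Reagents that add atoms: lithium hydroxide (hydroxide oxygen), [Li+].[OH-]
Why: Saponification (base-mediated acyl–oxygen cleavage) leaves the enol ether untouched because it is labile only to aqueous acid, and acidification with acetic acid in the cold liberates the acid without the C-protonation that would lead to a β-keto acid and decarboxylation.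

Step 7
Reactants: 15 3-methoxy-2-(3-methylbutyl)-3-(3,4,5-trimethoxyphenyl)prop-2-enoic acid; 8 3,5-dimethoxy-2-(trimethylsilyl)phenyl trifluoromethanesulfonate
Product: 21 5,7-dimethoxy-3-(3-methylbutyl)-2-(3,4,5-trimethoxyphenyl)-4H-chromen-4-one, via caesium carboxylate 16 (not isolated), via 3,5-dimethoxybenzyne 17 (not isolated), via aryl anion ester 18 (not isolated), via benzoxete alkoxide 19 (not isolated), via phenoxide enone 20 (not isolated)
Conditions: CsOH·H2O (1 equiv), MeOH, rt, then evaporate and dry (PhMe azeotrope, vacuum); 8 (2 equiv), CsF (4 equiv), THF, 125 °C, sealed tube; if 20 persists, HCl/MeOH, 60 °C in the same flask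
Reagents that add atoms: none
Why: Fluoride removes the silyl group of 8 and triflate departs to give aryne 17; the dry carboxylate 16 adds through oxygen to the aryne carbon remote from the flanking methoxy group (future C8a), the aryl anion at C4a (18) attacks its own ester carbonyl in a 4-exo-trig closure, and the strained benzoxete alkoxide 19 opens to the o-acyl phenoxide 20, which completes the net insertion into the C(=O)–O bond. Phenoxide O1 then adds to the β-carbon C2 of the vinylogous ester in a 6-endo-trig closure and methoxide is expelled, so ring C (the only ring formed) appears at the flavone oxidation level and no stereocentre is created. The closest known reaction type is the fluoride-induced insertion of arynes into the C–O bond of carboxylic acids to give o-hydroxyaryl ketones, which with α,β-unsaturated acids continues by oxa-Michael closure to chromanones; the tetrasubstituted β-methoxy acid is an extension within that class, its methoxy group turning the closure into the addition–elimination familiar from o-hydroxyaryl β-alkoxy enones. The required regiochemistry (O at C8a, acyl at C4a) is secured by the methoxy group beside one aryne carbon, which distorts the aryne toward attack at the distal carbon and stabilises the anion ortho to itself. Acyl (1,2) attack rather than conjugate attack by the aryl anion is secured by the fully substituted, donor-deactivated β-carbon and by the short tether that holds only the carbonyl within reach. The salt form leaves no proton to divert the aryl anion to a simple aryl ester, and the masked β-carbonyl keeps the acid from decarboxylating.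

Step 8
Reactants: 21 5,7-dimethoxy-3-(3-methylbutyl)-2-(3,4,5-trimethoxyphenyl)-4H-chromen-4-one
Product: 22 asplenetin, 5,7-dihydroxy-3-(3-methylbutyl)-2-(3,4,5-trihydroxyphenyl)-4H-chromen-4-one
Conditions: BBr3 (10 equiv), CH2Cl2, −78 °C → rt; H2O, Na2S2O4, 0 °C, under Ar
Reagents that add atoms: none
Why: Boron tribromide ether cleavage (Lewis acid activation, then SN2 attack of bromide on the O-methyl groups) should remove all five methyl groups, the chelated C5 ether first, while the 3-alkylchromone core is inert to the reagent and the reductive, oxygen-free work-up protects the pyrogallol ring B.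

Compound list
1 | 3,5-dimethoxyphenol | COc1cc(O)cc(OC)c1 | starting material
2 | 3,5-dimethoxyphenyl N-isopropylcarbamate | COc1cc(OC)cc(OC(=O)NC(C)C)c1 | intermediate
3 | 3,5-dimethoxyphenyl N-isopropyl-N-(trimethylsilyl)carbamate | COc1cc(OC)cc(OC(=O)N(C(C)C)[Si](C)(C)C)c1 | intermediate
4 | [2-(N-isopropyl-N-trimethylsilylcarbamoyloxy)-4,6-dimethoxyphenyl]lithium | [Li]c1c(OC)cc(OC)cc1OC(=O)N(C(C)C)[Si](C)(C)C | intermediate
5 | 3,5-dimethoxy-2-(trimethylsilyl)phenyl N-isopropyl-N-(trimethylsilyl)carbamate | COc1cc(OC)c([Si](C)(C)C)c(OC(=O)N(C(C)C)[Si](C)(C)C)c1 | intermediate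
6 | 3,5-dimethoxy-2-(trimethylsilyl)phenyl N-isopropylcarbamate | COc1cc(OC)c([Si](C)(C)C)c(OC(=O)NC(C)C)c1 | intermediate
7 | 3,5-dimethoxy-2-(trimethylsilyl)phenol (present as its DBU-H phenoxide) | COc1cc(O)c([Si](C)(C)C)c(OC)c1 | intermediate
8 | 3,5-dimethoxy-2-(trimethylsilyl)phenyl trifluoromethanesulfonate (silicon between OMe and OTf) | COc1cc(OC)c([Si](C)(C)C)c(OS(=O)(=O)C(F)(F)F)c1 | intermediate
9 | ethyl 3-oxo-3-(3,4,5-trimethoxyphenyl)propanoate | CCOC(=O)CC(=O)c1cc(OC)c(OC)c(OC)c1 | starting material
10 | 1-bromo-3-methylbutane | CC(C)CCBr | starting material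
11 | ethyl 5-methyl-2-(3,4,5-trimethoxybenzoyl)hexanoate (racemic) | CCOC(=O)C(CCC(C)C)C(=O)c1cc(OC)c(OC)c(OC)c1 | intermediate
12 | potassium 3-ethoxy-2-(3-methylbutyl)-3-oxo-1-(3,4,5-trimethoxyphenyl)prop-1-en-1-olate | [K+].CCOC(=O)C(CCC(C)C)=C([O-])c1cc(OC)c(OC)c(OC)c1 | intermediate
13 | ethyl 3-methoxy-2-(3-methylbutyl)-3-(3,4,5-trimethoxyphenyl)prop-2-enoate (E/Z mixture) | CCOC(=O)C(CCC(C)C)=C(OC)c1cc(OC)c(OC)c(OC)c1 | intermediate
14 | lithium 3-methoxy-2-(3-methylbutyl)-3-(3,4,5-trimethoxyphenyl)prop-2-enoate | [Li+].[O-]C(=O)C(CCC(C)C)=C(OC)c1cc(OC)c(OC)c(OC)c1 | intermediate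
15 | 3-methoxy-2-(3-methylbutyl)-3-(3,4,5-trimethoxyphenyl)prop-2-enoic acid (E/Z mixture) | O=C(O)C(CCC(C)C)=C(OC)c1cc(OC)c(OC)c(OC)c1 | intermediate
16 | caesium 3-methoxy-2-(3-methylbutyl)-3-(3,4,5-trimethoxyphenyl)prop-2-enoate | [Cs+].[O-]C(=O)C(CCC(C)C)=C(OC)c1cc(OC)c(OC)c(OC)c1 | intermediate
17 | 3,5-dimethoxybenzyne (1,2-didehydro-3,5-dimethoxybenzene) | COC1=CC(OC)=CC#C1 | intermediate
18 | 2-caesio-3,5-dimethoxyphenyl 3-methoxy-2-(3-methylbutyl)-3-(3,4,5-trimethoxyphenyl)prop-2-enoate (aryl anion between OMe and the ester oxygen) | [Cs]c1c(OC)cc(OC)cc1OC(=O)C(CCC(C)C)=C(OC)c1cc(OC)c(OC)c(OC)c1 | intermediate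
19 | caesium 3,5-dimethoxy-2-[1-methoxy-5-methyl-1-(3,4,5-trimethoxyphenyl)hex-1-en-2-yl]-2H-1-benzoxet-2-olate | [Cs+].[O-]C1(Oc2cc(OC)cc(OC)c21)C(CCC(C)C)=C(OC)c1cc(OC)c(OC)c(OC)c1 | intermediate
20 | caesium 3,5-dimethoxy-2-[3-methoxy-2-(3-methylbutyl)-3-(3,4,5-trimethoxyphenyl)prop-2-enoyl]phenoxide | [Cs+].[O-]c1cc(OC)cc(OC)c1C(=O)C(CCC(C)C)=C(OC)c1cc(OC)c(OC)c(OC)c1 | intermediate
21 | 5,7-dimethoxy-3-(3-methylbutyl)-2-(3,4,5-trimethoxyphenyl)-4H-chromen-4-one | CC(C)CCc1c(-c2cc(OC)c(OC)c(OC)c2)oc2cc(OC)cc(OC)c2c1=O | intermediate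
22 | asplenetin, 5,7-dihydroxy-3-(3-methylbutyl)-2-(3,4,5-trihydroxyphenyl)-4H-chromen-4-one (no stereocentres) | CC(C)CCc1c(-c2cc(O)c(O)c(O)c2)oc2cc(O)cc(O)c2c1=O | target

Total step count: 8.
Longest linear sequence: 5 steps (9 → 11 → 13 → 15 → 21 → 22; the branch 1 → 2 → 6 → 8 → 21 → 22 is equally long).

Steps most likely to fail

Step 7. The aryl anion may be protonated by adventitious proton sources before the acyl shift, so that the sequence stops at O-arylation. Acyl transfer at the crowded tetrasubstituted acyl group may also be slow, or the phenoxide may be arylated by a second aryne before ring closure. Slow aryne release from sparingly soluble CsF and portionwise addition of 8 are the first countermeasures. The fallback uses established flavone chemistry, sets out from 1 and rejoins the route at 21. BF3·OEt2-mediated ortho-acylation of 1 with 5-methylhexanoic acid (Friedel–Crafts/Fries type, the boron chelate directing next to the hydroxyl) should give 1-(2-hydroxy-4,6-dimethoxyphenyl)-5-methylhexan-1-one F1. O-Aroylation with 3,4,5-trimethoxybenzoyl chloride in pyridine should give 3,5-dimethoxy-2-(5-methylhexanoyl)phenyl 3,4,5-trimethoxybenzoate F2. Baker–Venkataraman rearrangement (KOt-Bu, THF) should give 1-(2-hydroxy-4,6-dimethoxyphenyl)-2-(3-methylbutyl)-3-(3,4,5-trimethoxyphenyl)propane-1,3-dione F3, and cyclodehydration (H2SO4, AcOH, warm) should give 21.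

Step 5. Competing C-methylation of the ambident enolate would consume material as a quaternary keto ester. The fallback leaves enolate chemistry altogether, sets out from 11 and rejoins at 13. Acid-catalysed ketalisation with trimethyl orthoformate (TsOH cat., 60 °C) should give ethyl 2-[dimethoxy(3,4,5-trimethoxyphenyl)methyl]-5-methylhexanoate F4. Continued heating with the acid catalyst while volatiles are distilled off should eliminate methanol to the conjugated enol ether 13. Carbon alkylation is impossible in this manifold.

Step 6. Hydrolysis of the hindered, donor-deactivated ester may be slow, and any enol ether hydrolysis during acidification would be followed by decarboxylation. The fallback replaces hydrolysis by a fluoride-triggered ester cleavage, sets out from 11 and rejoins at 16. Thermal transesterification of 11 with 2-(trimethylsilyl)ethanol (DMAP cat., PhMe, reflux with removal of ethanol, via the acylketene) should give 2-(trimethylsilyl)ethyl 5-methyl-2-(3,4,5-trimethoxybenzoyl)hexanoate F5. O-Methylation under the conditions of step 5 should give 2-(trimethylsilyl)ethyl 3-methoxy-2-(3-methylbutyl)-3-(3,4,5-trimethoxyphenyl)prop-2-enoate F6. Treatment with CsF (DMF or THF, rt to 50 °C) should release the caesium carboxylate 16 by β-elimination without water or acid, ready for the aryne step in the same flask.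

Further compounds
F1 | step 7 | 1-(2-hydroxy-4,6-dimethoxyphenyl)-5-methylhexan-1-one | CC(C)CCCC(=O)c1c(O)cc(OC)cc1OC
F2 | step 7 | 3,5-dimethoxy-2-(5-methylhexanoyl)phenyl 3,4,5-trimethoxybenzoate | CC(C)CCCC(=O)c1c(OC)cc(OC)cc1OC(=O)c1cc(OC)c(OC)c(OC)c1
F3 | step 7 | 1-(2-hydroxy-4,6-dimethoxyphenyl)-2-(3-methylbutyl)-3-(3,4,5-trimethoxyphenyl)propane-1,3-dione | CC(C)CCC(C(=O)c1c(O)cc(OC)cc1OC)C(=O)c1cc(OC)c(OC)c(OC)c1
F4 | step 5 | ethyl 2-[dimethoxy(3,4,5-trimethoxyphenyl)methyl]-5-methylhexanoate | CCOC(=O)C(CCC(C)C)C(OC)(OC)c1cc(OC)c(OC)c(OC)c1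
F5 | step 6 | 2-(trimethylsilyl)ethyl 5-methyl-2-(3,4,5-trimethoxybenzoyl)hexanoate | C[Si](C)(C)CCOC(=O)C(CCC(C)C)C(=O)c1cc(OC)c(OC)c(OC)c1
F6 | step 6 | 2-(trimethylsilyl)ethyl 3-methoxy-2-(3-methylbutyl)-3-(3,4,5-trimethoxyphenyl)prop-2-enoate | C[Si](C)(C)CCOC(=O)C(CCC(C)C)=C(OC)c1cc(OC)c(OC)c(OC)c1
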